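## Analysis of the target

The target is a 3-hydroxyisoflavanone. Ring C is a chroman-4-one (O1, C2 as a CH2 group, C3, the C4 ketone). Ring A (C4a–C8a) carries hydroxyls at C5 and C7 and a prenyl group between them at C6. Ring B, attached at C3, is a 4'-hydroxy-2'-methoxy-3'-prenylphenyl group.

There is one stereocentre, C3, with the R configuration. It is a fully substituted carbinol carbon bearing the hydroxyl, ring B, C2 and the C4 carbonyl, so there is no relative stereochemistry to control, but the centre cannot be corrected by epimerisation once made.

The sensitive groups are: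
- the two prenyl alkenes, to which acid adds the neighbouring phenols to give dimethylchromans, and which exclude hydrogenolysis, peracids, osmylation and strong Lewis acids;
- the tertiary benzylic α-ketol, where acid can ionise the C3–O bond next to the electron-rich ring B and lead to the isoflavone, and base can trigger a ketol shift;
- the electron-rich phenols.

The synthesis is hard for two reasons. A tetrasubstituted α-hydroxy ketone carbon must be made enantioselectively next to a hindered, electron-rich aryl ketone. Ring A must also be substituted unambiguously, with the prenyl group at C6 and not C8, and O1 on the carbon next to C8–H.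

The strategy rests on one feature: C3 with its oxygen, C2 and ring B form a ring B aryl oxirane whose benzylic hydrogen has been replaced by the C4 acyl group, and O1 is the nucleophile that opens this oxirane at C2. The quaternary centre can therefore come from a simple secondary benzylic centre, and ring C from an acylation followed by an epoxide opening.

## Retrosynthetic reasoning

Target 26 carries three phenols. The last disconnections are therefore O–protecting-group bonds: the 4'-silyl ether of 25 and the two MOM ethers of 24. MOM was chosen for ring A because the same groups direct the lithiation that places the prenyl group and are inert to organolithium reagents. A triisopropylsilyl ether was chosen for ring B because it neither coordinates nor directs a base toward the neighbouring prenyl CH2. The forward order is acid first and fluoride second, so that the tertiary benzylic carbinol meets acid only while the para oxygen of ring B is still capped.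

In 24 the bonds C3–C4 and O1–C2 are cut together. This opens ring C, divides the molecule into two fragments of similar size (the ring B oxirane 11 and the ring A acyl donor 20), and turns the quaternary carbinol into the secondary benzylic centre of 11. Cutting C3–C4 alone would leave an acyclic α-hydroxy ketone with the same quaternary centre still to be made. Cutting the aryl–C3 bond would require an aryl nucleophile to add to a 1,2-dicarbonyl compound with facial control. In the forward direction the benzylic C–H of 11 has to be lithiated without loss of configuration, the carbanion acylated once, and the C8a oxygen freed in the same flask so that it can open the epoxide at C2. The cyclic acylal 20 meets the last two demands: addition to its carbonyl gives an intermediate that falls apart to the ketone and the phenoxide. Its bridge is a plain CH2 group and not the more common CMe2 group. The latter is installed only in strongly acidic anhydride media, which neither the MOM ethers nor the prenyl group would survive, whereas the methylene bridge is closed with base.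

Oxirane 11 is disconnected at its C–O bond to chlorohydrin 10, and 10 at the carbinol C–H bond to chloroketone 9, which comes from methyl ketone 7 by chlorination at the methyl group. The stereocentre of the whole synthesis is thus set in the reduction of an aryl ketone. A styrene epoxidation or dihydroxylation would be shorter on paper but would attack the more electron-rich prenyl alkene first; transfer hydrogenation does not touch it.

In 7 the two ether groups are removed to give the dihydroxy ketone 5 (via 6). The aryl–prenyl bond of 5 is traced back to the tertiary allyl ether 4 by a Claisen rearrangement; 4 comes from the propargyl ether 3 by semi-hydrogenation, and 3 from 1 and 2. The cut is made at the aryl–prenyl bond because the chelated hydroxy ketone of 4 steers the rearrangement to the position between the two oxygens, which direct C-alkylation of 1 does not do cleanly. The 4-oxygen is silylated before the 2-oxygen is methylated because only the 4-hydroxyl is free of the hydrogen bond to the ketone.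

Acylal 20 is opened at its two C–O bonds to salicylic acid 19, which is the oxidation product of aldehyde 18; the formyl carbon of 18 is removed to give phenol 17. This is the decisive simplification on the ring A side. Phenol 17 is symmetric, so formylation at either ortho position gives the same aldehyde. In it the prenyl group lies between the two MOM ethers (the later C6) and the free hydroxyl (the later O1) lies next to the unsubstituted carbon (the later C8). No choice between C6 and C8 ever has to be made.

The hydroxyl of 17 is disconnected to a C–H bond of 15: C5 of 15 is the only ring position without a neighbouring substituent and is the one a sterically controlled borylation selects. The prenyl group of 15 is removed to give 13 and 14. The carbon between the two MOM ethers of 13 is the most readily lithiated ring position, so lithiation and alkylation place the side chain there. 13 is the bis-MOM ether of 12.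

## Alternatives that were turned down

Alternative 1: Ring C is made first and ring A is built onto it.
- **Disconnection and key step:** C8–C8a and C4a–C5 are cut. A bis(silyloxy)diene that already carries the prenyl group, A2, would add to the C4a=C8a bond of an enantiopure 5-bromo-2,3-dihydropyran-4-one, A3. Two eliminations with desilylation would aromatise the adduct to A1, the target with its C3 and 4' oxygens as MOM ethers.
- **For:** The prenyl group is placed at C6 by the polarity of the diene alone, the C5 and C7 hydroxyls appear unprotected, and no symmetric phenol is needed. On this point it is stronger than the chosen route, which spends six steps on ring A.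
- **Against:** The dienophile is a vinylogous ester and therefore electron-rich. Its reacting carbon C4a is fully substituted and sits next to the quaternary C3, and the diene terminus that must bond to it is also fully substituted, so the C4a–C5 bond would form between two congested, electronically mismatched carbons. More important, A3 already contains the quaternary carbinol centre, so the stereochemical problem is only moved into a heterocycle that needs its own enantioselective synthesis. The tertiary MOM ether at C3 can be removed only with acid strong enough to ionise the C3–O bond.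
- **Comparison:** The chosen strategy offers a stereocentre from a ketone reduction, a free tertiary hydroxyl throughout, and precursors made by routine aromatic chemistry.

Alternative 2: The only skeletal bond cut is C3–C4. This is the strongest competitor.
- **Disconnection and key step:** A keto aldehyde, A5, in which the ring A aldehyde is linked through O1 and C2 to the ring B ketone, would be closed by a chiral triazolium carbene. The Breslow intermediate of the aldehyde adds to the ketone and gives A4, the target as its tris-MOM ether.
- **For:** The reaction type is established for 3-hydroxychroman-4-ones, the stereocentre is set catalytically in the ring-closing step, and A5 would be assembled by one etherification from a salicylaldehyde and a chloroketone. The route would be shorter by about four steps. On precedent and step count it is better than the chosen strategy.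
- **Against:** The aldehyde is flanked by two oxygen substituents on a phloroglucinol-type ring, which slows formation of the Breslow intermediate. The ketone is an electron-rich, ortho-substituted aryl ketone and a poor acceptor. The O–CH2–C=O unit is enolisable and lies next to the aldehyde, so base can divert A5 irreversibly by an intramolecular aldol condensation of the Rap–Stoermer type. The benzoin step is reversible, so the enantiomeric purity depends on a catalyst–substrate match that cannot be predicted for this substitution pattern.
- **Comparison:** The chosen strategy separates the two tasks. The configuration is fixed beforehand in a transfer hydrogenation of a simple aryl ketone and then carried into the quaternary centre by a substitution with retention, while two bonds of ring C form in one flask. Because A5 differs from intermediates of the chosen route only in its ring B protecting group, this alternative is kept as the fallback for the key step.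

Alternative 3: Ring C would be closed onto an aryne.
- **Disconnection and key step:** O1–C8a and C4–C4a are cut. Fluoride would generate the ring A aryne from the silyl triflate A7, the primary alkoxide of the hydroxy ester A8 would add at C8a, and the aryl anion formed at C4a would attack the ester. This gives A6, the target as its tetrakis-MOM ether.
- **For:** Two bonds and ring C are formed in one step, as in the chosen route. The regiochemistry of the aryne addition is the natural one (the nucleophile adds away from the C5 alkoxy group and the anion forms next to it). No organolithium has to be generated beside a prenyl group, so on this point it is milder than the chosen key step.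
- **Against:** A7 is a hexasubstituted benzene whose ortho-silyl triflate unit has to be installed on a prenylated, electron-rich phenol in several extra steps. A8 contains the quaternary stereocentre, and the obvious ways to make it (dihydroxylation or epoxidation of an aryl acrylate) do not distinguish the acrylate from the prenyl alkene. The alkoxide of A8 is that of a β-hydroxy ester and can fragment by retro-aldol loss of C2, which would also racemise C3. Arynes undergo ene reactions with trisubstituted alkenes bearing allylic hydrogens, and each partner has such a group. A6 again carries a tertiary MOM ether at C3.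
- **Comparison:** The chosen strategy reaches both precursors by shorter, more ordinary sequences, takes its stereocentre from a reduction that tolerates the prenyl group, and never protects the tertiary hydroxyl.

Key step: step 15

Remark on the chemistry: prenyl stands for 3-methylbut-2-en-1-yl, MOM for methoxymethyl and TIPS for triisopropylsilyl. The facial sense of the transfer hydrogenation in step 7 is assumed to follow the usual model for aryl ketones; the enantiomeric ligand would be used if the chlorohydrin proved to be S.

## Route

Step 1
Reactants: 1 2',4'-dihydroxyacetophenone; 2 3-chloro-3-methylbut-1-yne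
Product: 3 1-[2-hydroxy-4-(2-methylbut-3-yn-2-yloxy)phenyl]ethan-1-one
Conditions: K2CO3, KI, CuI (cat.), acetone, reflux
Reagents that add atoms: none
Why: Copper-assisted Williamson-type O-alkylation with a tertiary propargylic chloride; only the 4-hydroxyl reacts because the 2-hydroxyl is tied up in a hydrogen bond to the ketone.

Step 2
Reactants: 3 1-[2-hydroxy-4-(2-methylbut-3-yn-2-yloxy)phenyl]ethan-1-one
Product: 4 1-[2-hydroxy-4-(2-methylbut-3-en-2-yloxy)phenyl]ethan-1-one
Conditions: H2 (1 atm), Pd/CaCO3 poisoned with Pb(OAc)2 (Lindlar catalyst), quinoline, EtOAc, rt
Reagents that add atoms: none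
Why: Lindlar semi-hydrogenation stops at the alkene and leaves the ketone and the aryl ether untouched.

Step 3
Reactants: 4 1-[2-hydroxy-4-(2-methylbut-3-en-2-yloxy)phenyl]ethan-1-one
Product: 5 1-(2,4-dihydroxy-3-prenylphenyl)ethan-1-one
Conditions: PhNEt2, 130 °C
Reagents that add atoms: none
Why: Aromatic Claisen rearrangement; the [3,3] shift inverts the 1,1-dimethylallyl group to a prenyl group and goes to the carbon between the two oxygens, because the chelated hydroxy ketone fixes the ring double bond on that side.

Step 4
Reactants: 5 1-(2,4-dihydroxy-3-prenylphenyl)ethan-1-one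
Product: 6 1-[2-hydroxy-3-prenyl-4-(triisopropylsilyloxy)phenyl]ethan-1-one
Conditions: i-Pr3SiCl, imidazole, DMF, rt
Reagents that add atoms: triisopropylsilyl chloride, CC(C)[Si](Cl)(C(C)C)C(C)C
Why: Silylation of the free 4-hydroxyl; the chelated 2-hydroxyl is much less reactive and stays free for the next step.

Step 5
Reactants: 6 1-[2-hydroxy-3-prenyl-4-(triisopropylsilyloxy)phenyl]ethan-1-one
Product: 7 1-[2-methoxy-3-prenyl-4-(triisopropylsilyloxy)phenyl]ethan-1-one
Conditions: MeI, K2CO3, acetone, reflux
Reagents that add atoms: iodomethane, CI
Why: Williamson methylation of the remaining chelated phenol in an aprotic medium, in which the hindered aryl silyl ether is expected to survive.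

Step 6
Reactants: 7 1-[2-methoxy-3-prenyl-4-(triisopropylsilyloxy)phenyl]ethan-1-one
Product: 9 2-chloro-1-[2-methoxy-3-prenyl-4-(triisopropylsilyloxy)phenyl]ethan-1-one, via trimethylsilyl enol ether 8 (not isolated)
Conditions: LiN(SiMe3)2, THF, −78 °C; Me3SiCl, −78 → 0 °C; then N-chlorosuccinimide, THF, 0 °C
Reagents that add atoms: N-chlorosuccinimide, O=C1CCC(=O)N1Cl
Why: Kinetic enolate silylation followed by chlorination of the silyl enol ether; the enol ether is far more nucleophilic than the prenyl alkene or the arene, so these never meet a free electrophilic halogen.

Step 7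
Reactants: 9 2-chloro-1-[2-methoxy-3-prenyl-4-(triisopropylsilyloxy)phenyl]ethan-1-one
Product: 10 (1R)-2-chloro-1-[2-methoxy-3-prenyl-4-(triisopropylsilyloxy)phenyl]ethan-1-ol
Conditions: RuCl(p-cymene)[(S,S)-TsDPEN] (cat.), HCO2H/Et3N (5:2), EtOAc, rt
Reagents that add atoms: none
Why: Noyori asymmetric transfer hydrogenation of an aryl chloromethyl ketone; the (S,S) ligand is expected to deliver hydride to the face that gives the R chlorohydrin, which sets the only stereocentre of the route, and the isolated prenyl alkene is not reduced.

Step 8
Reactants: 10 (1R)-2-chloro-1-[2-methoxy-3-prenyl-4-(triisopropylsilyloxy)phenyl]ethan-1-ol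
Product: 11 (2R)-2-[2-methoxy-3-prenyl-4-(triisopropylsilyloxy)phenyl]oxirane
Conditions: KOt-Bu, THF, 0 °C
Reagents that add atoms: none
Why: Intramolecular Williamson closure of the chlorohydrin alkoxide, which does not touch the carbinol stereocentre; an aprotic base is used because the electron-rich aryl oxirane is labile to acid and alcohols, and it should be purified on base-washed silica and used at once.

Step 9
Reactants: 12 resorcinol
Product: 13 1,3-bis(methoxymethoxy)benzene
Conditions: NaH, MeOCH2Cl, DMF, 0 °C → rt
Reagents that add atoms: chloromethyl methyl ether, COCCl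
Why: Double O-alkylation of the phenoxide; the MOM ethers later direct the lithiation and resist organolithium reagents.

Step 10
Reactants: 13 1,3-bis(methoxymethoxy)benzene; 14 prenyl bromide
Product: 15 1,3-bis(methoxymethoxy)-2-prenylbenzene
Conditions: n-BuLi, THF, 0 °C → rt; then CuI (cat.), 14, −78 °C → rt
Reagents that add atoms: none
Why: Directed ortho-metalation at the carbon between the two MOM ethers, which both activate it, followed by alkylation of the aryl metal with the allylic bromide.

Step 11
Reactants: 15 1,3-bis(methoxymethoxy)-2-prenylbenzene
Product: 17 3,5-bis(methoxymethoxy)-4-prenylphenol, via aryl pinacol boronate 16 (not isolated)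
Conditions: [Ir(OMe)(cod)]2 (cat.), 4,4'-di-tert-butyl-2,2'-bipyridine, B2pin2, THF, 70 °C; then 30% H2O2, NaOH (aq), 0 °C
Reagents that add atoms: hydrogen peroxide, OO
Why: Sterically controlled iridium-catalysed C–H borylation goes to C5, the only ring C–H not flanked by a substituent, and alkaline peroxide oxidises the C–B bond to the phenol without touching the alkene; the product is symmetric, so its two ortho positions are equivalent.

Step 12
Reactants: 17 3,5-bis(methoxymethoxy)-4-prenylphenol
Product: 18 6-hydroxy-2,4-bis(methoxymethoxy)-3-prenylbenzaldehyde
Conditions: MgCl2, Et3N, (CH2O)n, MeCN, reflux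
Reagents that add atoms: paraformaldehyde (as formaldehyde), C=O
Why: Magnesium-mediated ortho-formylation (Casnati–Skattebøl) puts the formyl group next to the free hydroxyl only; either ortho position gives the same product, which fixes the prenyl group between the two MOM ethers, the later C6.

Step 13
Reactants: 18 6-hydroxy-2,4-bis(methoxymethoxy)-3-prenylbenzaldehyde
Product: 19 6-hydroxy-2,4-bis(methoxymethoxy)-3-prenylbenzoic acid
Conditions: NaClO2, NaH2PO4, 2-methyl-2-butene, t-BuOH/H2O, 0 °C → rt
Reagents that add atoms: sodium chlorite, [Na+].[O-]Cl=O
Why: Pinnick oxidation of the aldehyde in buffered medium; excess 2-methyl-2-butene takes up the hypochlorous acid before it reaches the prenyl alkene or the ring.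

Step 14
Reactants: 19 6-hydroxy-2,4-bis(methoxymethoxy)-3-prenylbenzoic acid
Product: 20 5,7-bis(methoxymethoxy)-6-prenyl-4H-1,3-benzodioxin-4-one
Conditions: CH2Br2, K3PO4, MeCN, 85 °C (sealed tube)
Reagents that add atoms: dibromomethane, BrCBr
Why: Double O-alkylation of the carboxylate and the neighbouring phenoxide by the dihalomethane closes the six-membered acylal under basic conditions, as in the methylenation of catechols, so the MOM ethers and the prenyl group are spared the strong acid that an isopropylidene acylal would need.

Step 15
Reactants: 11 (2R)-2-[2-methoxy-3-prenyl-4-(triisopropylsilyloxy)phenyl]oxirane; 20 5,7-bis(methoxymethoxy)-6-prenyl-4H-1,3-benzodioxin-4-one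
Product: 24 (3R)-3-hydroxy-5,7-bis(methoxymethoxy)-3-[2-methoxy-3-prenyl-4-(triisopropylsilyloxy)phenyl]-6-prenyl-2,3-dihydro-4H-chromen-4-one, via oxiranyllithium 21 (not isolated), via tetrahedral lithium alkoxide 22 (not isolated), via epoxy ketone phenoxide 23 (not isolated)
Conditions: s-BuLi, TMEDA, THF, −98 °C, 10 min; then 20 in THF, −98 °C → rt; NH4Cl (aq)
Reagents that add atoms: none
Why: Proposed new method: s-BuLi/TMEDA removes the benzylic oxirane proton of 11 at −98 °C, where the oxiranyllithium 21 is configurationally stable, and 21 adds with retention to the acylal carbonyl of 20 (held in the plane of ring A by the fused ring and open on both faces) to give alkoxide 22, which forms the C3–C4 bond. On warming, 22 collapses to the aryl ketone, and the expelled aryloxymethoxide loses formaldehyde to leave the C8a phenoxide of 23. That phenoxide opens the keto epoxide at its CH2 carbon in a 6-endo SN2 closure that forms O1–C2 and ring C and turns the epoxide oxygen into the C3 hydroxyl; the 5-exo mode is shut out because the other epoxide carbon is fully substituted. The closest known reaction types are the α-lithiation of aryl oxiranes with stereoretentive trapping by carbonyl electrophiles, the opening of 1,3-benzodioxin-4-ones by nucleophiles with release of the phenoxide, and the base-induced cyclisation of 2'-hydroxyaryl epoxy ketones to 3-hydroxychromanones; their combination in one flask is not known. The new quaternary stereocentre is controlled only by the configuration of 11 and by retention in the substitution at the carbon–lithium bond, so the R centre of 11 becomes the R centre at C3. The step needs lithiation at the oxirane C–H and not at the prenyl CH2 of ring B (secured by the short time at −98 °C, by the methoxy and oxirane oxygens that hold the base next to that C–H, and by the bulky, non-coordinating silyl ether on the far side of the prenyl group), single addition (no ketone is present while organolithium remains, because 22 persists at low temperature) and 6-endo opening (secured by the substitution pattern of the epoxide).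

Step 16
Reactants: 24 (3R)-3-hydroxy-5,7-bis(methoxymethoxy)-3-[2-methoxy-3-prenyl-4-(triisopropylsilyloxy)phenyl]-6-prenyl-2,3-dihydro-4H-chromen-4-one
Product: 25 (3R)-3,5,7-trihydroxy-3-[2-methoxy-3-prenyl-4-(triisopropylsilyloxy)phenyl]-6-prenyl-2,3-dihydro-4H-chromen-4-one
Conditions: HCl (3 M, aq)/MeOH–THF, rt → 40 °C
Reagents that add atoms: none
Why: Acid-catalysed acetal exchange with methanol removes both phenolic MOM ethers, the chelated one at C5 first; the aryl triisopropylsilyl ether is stable to dilute acid and keeps the 4'-oxygen from forming a quinone methide while the tertiary carbinol is exposed to acid.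

Step 17
Reactants: 25 (3R)-3,5,7-trihydroxy-3-[2-methoxy-3-prenyl-4-(triisopropylsilyloxy)phenyl]-6-prenyl-2,3-dihydro-4H-chromen-4-one
Product: 26 (3R)-3,5,7-trihydroxy-3-(4-hydroxy-2-methoxy-3-prenylphenyl)-6-prenyl-2,3-dihydro-4H-chromen-4-one
Conditions: Bu4NF, AcOH, THF, 0 °C
Reagents that add atoms: none
Why: Fluoride cleaves the aryl silyl ether; acetic acid buffers the phenoxides so that the α-ketol is not exposed to strong base.

## Compound list

1 | 2',4'-dihydroxyacetophenone | CC(=O)c1ccc(O)cc1O | starting material
2 | 3-chloro-3-methylbut-1-yne | CC(C)(Cl)C#C | starting material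
3 | 1-[2-hydroxy-4-(2-methylbut-3-yn-2-yloxy)phenyl]ethan-1-one | CC(=O)c1ccc(OC(C)(C)C#C)cc1O | intermediate
4 | 1-[2-hydroxy-4-(2-methylbut-3-en-2-yloxy)phenyl]ethan-1-one | CC(=O)c1ccc(OC(C)(C)C=C)cc1O | intermediate
5 | 1-(2,4-dihydroxy-3-prenylphenyl)ethan-1-one | CC(=O)c1ccc(O)c(CC=C(C)C)c1O | intermediate
6 | 1-[2-hydroxy-3-prenyl-4-(triisopropylsilyloxy)phenyl]ethan-1-one | CC(=O)c1ccc(O[Si](C(C)C)(C(C)C)C(C)C)c(CC=C(C)C)c1O | intermediate
7 | 1-[2-methoxy-3-prenyl-4-(triisopropylsilyloxy)phenyl]ethan-1-one | CC(=O)c1ccc(O[Si](C(C)C)(C(C)C)C(C)C)c(CC=C(C)C)c1OC | intermediate
8 | trimethylsilyl enol ether of 7 | C=C(O[Si](C)(C)C)c1ccc(O[Si](C(C)C)(C(C)C)C(C)C)c(CC=C(C)C)c1OC | intermediate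
9 | 2-chloro-1-[2-methoxy-3-prenyl-4-(triisopropylsilyloxy)phenyl]ethan-1-one | ClCC(=O)c1ccc(O[Si](C(C)C)(C(C)C)C(C)C)c(CC=C(C)C)c1OC | intermediate
10 | (1R)-2-chloro-1-[2-methoxy-3-prenyl-4-(triisopropylsilyloxy)phenyl]ethan-1-ol | COc1c([C@@H](O)CCl)ccc(O[Si](C(C)C)(C(C)C)C(C)C)c1CC=C(C)C | intermediate
11 | (2R)-2-[2-methoxy-3-prenyl-4-(triisopropylsilyloxy)phenyl]oxirane | COc1c([C@@H]2CO2)ccc(O[Si](C(C)C)(C(C)C)C(C)C)c1CC=C(C)C | intermediate
12 | resorcinol | Oc1cccc(O)c1 | starting material
13 | 1,3-bis(methoxymethoxy)benzene | COCOc1cccc(OCOC)c1 | intermediate
14 | prenyl bromide (1-bromo-3-methylbut-2-ene) | CC(C)=CCBr | starting material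
15 | 1,3-bis(methoxymethoxy)-2-prenylbenzene | COCOc1cccc(OCOC)c1CC=C(C)C | intermediate
16 | 2-[3,5-bis(methoxymethoxy)-4-prenylphenyl]-4,4,5,5-tetramethyl-1,3,2-dioxaborolane | COCOc1cc(B2OC(C)(C)C(C)(C)O2)cc(OCOC)c1CC=C(C)C | intermediate
17 | 3,5-bis(methoxymethoxy)-4-prenylphenol | COCOc1cc(O)cc(OCOC)c1CC=C(C)C | intermediate
18 | 6-hydroxy-2,4-bis(methoxymethoxy)-3-prenylbenzaldehyde | O=Cc1c(O)cc(OCOC)c(CC=C(C)C)c1OCOC | intermediate
19 | 6-hydroxy-2,4-bis(methoxymethoxy)-3-prenylbenzoic acid | OC(=O)c1c(O)cc(OCOC)c(CC=C(C)C)c1OCOC | intermediate
20 | 5,7-bis(methoxymethoxy)-6-prenyl-4H-1,3-benzodioxin-4-one | O=C1OCOc2cc(OCOC)c(CC=C(C)C)c(OCOC)c12 | intermediate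
21 | {(2R)-2-[2-methoxy-3-prenyl-4-(triisopropylsilyloxy)phenyl]oxiran-2-yl}lithium, configuration retained from 11 | COc1c([C@]2([Li])CO2)ccc(O[Si](C(C)C)(C(C)C)C(C)C)c1CC=C(C)C | intermediate
22 | lithium alkoxide from addition of 21 to the C4 carbonyl of 20 (C4 configuration not defined) | [Li]OC1(OCOc2cc(OCOC)c(CC=C(C)C)c(OCOC)c12)[C@]3(CO3)c4ccc(O[Si](C(C)C)(C(C)C)C(C)C)c(CC=C(C)C)c4OC | intermediate
23 | lithium 2-{[(2R)-2-aryloxiran-2-yl]carbonyl}-3,5-bis(methoxymethoxy)-4-prenylphenoxide (aryl = 2-methoxy-3-prenyl-4-(triisopropylsilyloxy)phenyl) | [Li]Oc1cc(OCOC)c(CC=C(C)C)c(OCOC)c1C(=O)[C@]2(CO2)c3ccc(O[Si](C(C)C)(C(C)C)C(C)C)c(CC=C(C)C)c3OC | intermediate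
24 | (3R)-3-hydroxy-5,7-bis(methoxymethoxy)-3-[2-methoxy-3-prenyl-4-(triisopropylsilyloxy)phenyl]-6-prenyl-2,3-dihydro-4H-chromen-4-one | COc1c([C@@]2(O)COc3cc(OCOC)c(CC=C(C)C)c(OCOC)c3C2=O)ccc(O[Si](C(C)C)(C(C)C)C(C)C)c1CC=C(C)C | intermediate
25 | (3R)-3,5,7-trihydroxy-3-[2-methoxy-3-prenyl-4-(triisopropylsilyloxy)phenyl]-6-prenyl-2,3-dihydro-4H-chromen-4-one | COc1c([C@@]2(O)COc3cc(O)c(CC=C(C)C)c(O)c3C2=O)ccc(O[Si](C(C)C)(C(C)C)C(C)C)c1CC=C(C)C | intermediate
26 | (3R)-3,5,7-trihydroxy-3-(4-hydroxy-2-methoxy-3-prenylphenyl)-6-prenyl-2,3-dihydro-4H-chromen-4-one | COc1c([C@@]2(O)COc3cc(O)c(CC=C(C)C)c(O)c3C2=O)ccc(O)c1CC=C(C)C | target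

## Step count and risk

Total step count: 17. Longest linear sequence: 11 steps (steps 1–8 and 15–17, from 1 to 26). The ring A branch has 6 steps (9–14).

Least certain steps:

**Step 15 (key step).** Three things may go wrong. The base may deprotonate the doubly activated prenyl CH2 of ring B instead of the oxirane C–H. The carbenoid-like oxiranyllithium may decompose before it adds to the hindered carbonyl. The released formaldehyde may be captured by the phenoxide (at oxygen or at C8) while the lithium-chelated phenoxide opens the epoxide only slowly; a polar co-solvent added after the acylation would speed the ring closure.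
The fallback uses known chemistry, sets out from aldehyde 18 and chloroketone 9, and returns at 24. Aldehyde 18 is O-alkylated with 9 (K2CO3, NaI cat., acetone, rt, mild enough to avoid aldol condensation) to give 6-{2-[2-methoxy-3-prenyl-4-(triisopropylsilyloxy)phenyl]-2-oxoethoxy}-2,4-bis(methoxymethoxy)-3-prenylbenzaldehyde F1. An aminoindanol-derived N-pentafluorophenyl triazolium tetrafluoroborate with Et3N in toluene then converts the aldehyde into its Breslow intermediate, which adds to the ketone in an intramolecular crossed benzoin reaction and gives 24. The catalyst enantiomer would be chosen to give the 3R alcohol. No lithiation is involved, and both substrates are intermediates of the main route.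

**Step 11.** The iridium hydride and the pinacolborane formed during the borylation may hydroborate or isomerise the prenyl alkene.
The fallback sets out from 13 and returns at 17; it borylates before the alkene is in the molecule. The same iridium-catalysed borylation of 13 gives 2-[3,5-bis(methoxymethoxy)phenyl]-4,4,5,5-tetramethyl-1,3,2-dioxaborolane F2, which is oxidised in the same flask (H2O2, NaOH) to 3,5-bis(methoxymethoxy)phenol F3. Silylation (i-Pr3SiCl, imidazole) gives [3,5-bis(methoxymethoxy)phenoxy]triisopropylsilane F4. n-BuLi lithiates F4 between the two MOM ethers, since the bulky silyl ether does not direct, and alkylation with 14 gives [3,5-bis(methoxymethoxy)-4-prenylphenoxy]triisopropylsilane F5. Bu4NF then frees phenol 17.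

**Step 14.** Intermolecular alkylation may give methylene-bridged dimers and oligomers, and the electron-rich salicylate may lose CO2 on heating.
The fallback sets out from 19 and returns at 20; it forms the two C–O bonds separately at room temperature. Chloromethyl chlorosulfate under phase transfer (NaHCO3, Bu4NHSO4, CH2Cl2/H2O) alkylates only the carboxylate and gives chloromethyl 6-hydroxy-2,4-bis(methoxymethoxy)-3-prenylbenzoate F6. Cs2CO3 in dilute MeCN then closes the acylal ring to 20 by intramolecular O-alkylation of the phenoxide.

**Step 16.** Acid may ionise the tertiary benzylic C3–O bond, leading to loss of water toward the isoflavone or to exchange with methanol. It may also add the freed phenols to the prenyl alkenes.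
The fallback sets out from 24 and returns at 26 without passing through 25; it avoids protic acid altogether. Me3SiOSO2CF3 with 2,2'-bipyridyl in CH2Cl2 at 0 °C exchanges the two aryl MOM ethers for trimethylsilyl ethers and silylates the tertiary hydroxyl, giving (3R)-3-[2-methoxy-3-prenyl-4-(triisopropylsilyloxy)phenyl]-6-prenyl-3,5,7-tris(trimethylsilyloxy)-2,3-dihydro-4H-chromen-4-one F7. Bu4NF buffered with AcOH then removes all four silyl groups and gives 26.

## Further compounds

F1 | step 15 | 6-{2-[2-methoxy-3-prenyl-4-(triisopropylsilyloxy)phenyl]-2-oxoethoxy}-2,4-bis(methoxymethoxy)-3-prenylbenzaldehyde | COc1c(C(=O)COc2cc(OCOC)c(CC=C(C)C)c(OCOC)c2C=O)ccc(O[Si](C(C)C)(C(C)C)C(C)C)c1CC=C(C)C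
F2 | step 11 | 2-[3,5-bis(methoxymethoxy)phenyl]-4,4,5,5-tetramethyl-1,3,2-dioxaborolane | COCOc1cc(B2OC(C)(C)C(C)(C)O2)cc(OCOC)c1
F3 | step 11 | 3,5-bis(methoxymethoxy)phenol | COCOc1cc(O)cc(OCOC)c1
F4 | step 11 | [3,5-bis(methoxymethoxy)phenoxy]triisopropylsilane | COCOc1cc(O[Si](C(C)C)(C(C)C)C(C)C)cc(OCOC)c1
F5 | step 11 | [3,5-bis(methoxymethoxy)-4-prenylphenoxy]triisopropylsilane | COCOc1cc(O[Si](C(C)C)(C(C)C)C(C)C)cc(OCOC)c1CC=C(C)C
F6 | step 14 | chloromethyl 6-hydroxy-2,4-bis(methoxymethoxy)-3-prenylbenzoate | ClCOC(=O)c1c(O)cc(OCOC)c(CC=C(C)C)c1OCOC
F7 | step 16 | (3R)-3-[2-methoxy-3-prenyl-4-(triisopropylsilyloxy)phenyl]-6-prenyl-3,5,7-tris(trimethylsilyloxy)-2,3-dihydro-4H-chromen-4-one | COc1c([C@@]2(O[Si](C)(C)C)COc3cc(O[Si](C)(C)C)c(CC=C(C)C)c(O[Si](C)(C)C)c3C2=O)ccc(O[Si](C(C)C)(C(C)C)C(C)C)c1CC=C(C)C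
A1 | alternative 1 | 3-O,4'-O-bis(methoxymethyl) ether of the target | COc1c([C@@]2(OCOC)COc3cc(O)c(CC=C(C)C)c(O)c3C2=O)ccc(OCOC)c1CC=C(C)C
A2 | alternative 1 | 1-methoxy-2-prenyl-1,3-bis(trimethylsilyloxy)buta-1,3-diene (alkene geometry not defined) | COC(O[Si](C)(C)C)=C(CC=C(C)C)C(=C)O[Si](C)(C)C
A3 | alternative 1 | 5-bromo-3-(methoxymethoxy)-3-[2-methoxy-4-(methoxymethoxy)-3-prenylphenyl]-2,3-dihydro-4H-pyran-4-one, C3 arranged as in the target | COc1c([C@@]2(OCOC)COC=C(Br)C2=O)ccc(OCOC)c1CC=C(C)C
A4 | alternative 2 | 5-O,7-O,4'-O-tris(methoxymethyl) ether of the target | COc1c([C@@]2(O)COc3cc(OCOC)c(CC=C(C)C)c(OCOC)c3C2=O)ccc(OCOC)c1CC=C(C)C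
A5 | alternative 2 | 6-{2-[2-methoxy-4-(methoxymethoxy)-3-prenylphenyl]-2-oxoethoxy}-2,4-bis(methoxymethoxy)-3-prenylbenzaldehyde | COc1c(C(=O)COc2cc(OCOC)c(CC=C(C)C)c(OCOC)c2C=O)ccc(OCOC)c1CC=C(C)C
A6 | alternative 3 | 3-O,5-O,7-O,4'-O-tetrakis(methoxymethyl) ether of the target | COc1c([C@@]2(OCOC)COc3cc(OCOC)c(CC=C(C)C)c(OCOC)c3C2=O)ccc(OCOC)c1CC=C(C)C
A7 | alternative 3 | 3,5-bis(methoxymethoxy)-4-prenyl-2-(trimethylsilyl)phenyl trifluoromethanesulfonate | COCOc1cc(OS(=O)(=O)C(F)(F)F)c([Si](C)(C)C)c(OCOC)c1CC=C(C)C
A8 | alternative 3 | methyl 3-hydroxy-2-(methoxymethoxy)-2-[2-methoxy-4-(methoxymethoxy)-3-prenylphenyl]propanoate, C2 arranged as C3 of the target | COc1c([C@@](C(=O)OC)(OCOC)CO)ccc(OCOC)c1CC=C(C)C
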